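**Plan**

Numbering (farnesane): OCH2 = C1, chain olefin C2=C3, ring CH = C6, methylene-bearing ring carbon = C7, carbinol = C10, CMe2 = C11.
Cuts, in retrosynthetic order: the C1–O aryl ether; C7=CH2 and C2=C3, which uncovers a C7/C3 1,5-diketone; then C7–C6 and C4–C5 together (enol–olefin [2+2], the temporary C7–C4 bond being broken again by retro-aldol); C8–C9 (diketone dianion + oxirane); C10–C11 (reverse prenylation).
Forward: the acyclic chain is assembled first (prenyl unit + chloroacetaldehyde → oxirane → + acetylacetone), the only carbocycle closes in the photochemical step, C1/C2 and the exocyclic CH2 are added, and the coumarin is attached last.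
Enabling feature: ring carbon C6 bears two vicinal carbon arms, ring C7 (a ketone masked as the methylene) and chain C5–C4–C3 (C3 a ketone masked as the methyl-bearing olefin carbon). This 1,5-dicarbonyl array across C6–C5 is what a De Mayo reaction lays down on a vinyl group (C6=C5) held on the quaternary ring carbon C11.
Stereochemistry: C10 (S) comes from hydrolytic kinetic resolution of the oxirane. C6 is created in the photoreaction, brought to the cis relation with C10 by equilibration α to the C7 ketone after the methyl ketone has been olefinated (step 8), and frozen by non-basic methylenation. The 2E geometry comes from the HWE reaction.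

Key step: step 6

Assumption: the (R,R)-(salen)Co catalyst is taken to hydrolyse the (S)-oxirane, as with simple alkyl oxiranes; if the sense is opposite for this substrate, the mirror-image catalyst is used.

**Route**

Step 1
Reactants: 1 1-bromo-3-methylbut-2-ene (prenyl bromide); 2 chloroacetaldehyde (50 wt% in water)
Product: 4 rac-1-chloro-3,3-dimethylpent-4-en-2-ol, via prenylzinc bromide 3 (not isolated)
Conditions: Zn dust, THF/sat. aq. NH4Cl, 0 °C → rt
Reagents that add atoms: none
Why: Aqueous Barbier allylation, in which the allylzinc species adds through its γ-carbon (cyclic SE2′ transition state), so the quaternary C11 with its vinyl group is bonded to the carbinol carbon C10 and the chloride is kept for ring closure; C10 is racemic at this stage.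

Step 2
Reactants: 4 rac-1-chloro-3,3-dimethylpent-4-en-2-ol
Product: 5 rac-2-(2-methylbut-3-en-2-yl)oxirane
Conditions: NaOH (2 M aq.), Et2O, 0 °C → rt; distillation
Reagents that add atoms: none
Why: Intramolecular Williamson etherification (3-exo-tet displacement of chloride by the alkoxide), the standard chlorohydrin-to-oxirane closure.

Step 3
Reactants: 5 rac-2-(2-methylbut-3-en-2-yl)oxirane
Product: 6 (2R)-2-(2-methylbut-3-en-2-yl)oxirane
Conditions: (R,R)-(salen)Co(III)OAc (1–2 mol%), H2O (0.55 equiv), 0 °C → rt; distillation from the diol
Reagents that add atoms: none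
Why: Jacobsen hydrolytic kinetic resolution, in which the chiral Co(III) complex hydrolyses one enantiomer of a terminal oxirane at its CH2 terminus much faster than the other (tert-alkyl oxiranes are established substrates), so the unreacted (R)-oxirane should be recovered enantiomerically enriched; this fixes C10.

Step 4
Reactants: 7 pentane-2,4-dione (acetylacetone); 6 (2R)-2-(2-methylbut-3-en-2-yl)oxirane
Product: 9 (7S)-7-hydroxy-8,8-dimethyldec-9-ene-2,4-dione, via acetylacetone dianion 8 (not isolated)
Conditions: 7 (1.5 equiv), NaH then n-BuLi, THF, 0 °C; 6, 0 °C → rt; AcOH, −78 °C, pH 7 buffer; used crude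
Reagents that add atoms: none
Why: Alkylation of a β-diketone dianion at its terminal carbanion, an SN2 opening of the oxirane at the unhindered CH2 that forms C8–C9 and leaves the C10–O bond (and so the configuration) untouched; cold neutral work-up and immediate silylation keep the free hydroxyl from adding to the C7 carbonyl.

Step 5
Reactants: 9 (7S)-7-hydroxy-8,8-dimethyldec-9-ene-2,4-dione
Product: 10 (7S)-7-(tert-butyldimethylsilyloxy)-8,8-dimethyldec-9-ene-2,4-dione
Conditions: TBSOTf (1.3 equiv), 2,6-lutidine, CH2Cl2, −78 → 0 °C; aq. NaHCO3, then dilute citric acid wash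
Reagents that add atoms: tert-butyldimethylsilyl trifluoromethanesulfonate (TBSOTf), CC(C)(C)[Si](C)(C)OS(=O)(=O)C(F)(F)F
Why: Silyl triflate/lutidine silylation is the standard protection of a hindered secondary alcohol next to a quaternary carbon; the hydrogen-bonded enol is far less nucleophilic under lutidine buffering and any O-silylation of it is reversed by the acidic wash, so only the C10 hydroxyl stays protected.

Step 6
Reactants: 10 (7S)-7-(tert-butyldimethylsilyloxy)-8,8-dimethyldec-9-ene-2,4-dione
Product: 12 (2S,4S)-4-(tert-butyldimethylsilyloxy)-3,3-dimethyl-2-(3-oxobutyl)cyclohexan-1-one (cis), via acetylcyclobutanol photoadduct 11 (not isolated)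
Conditions: hν (medium-pressure Hg lamp, Pyrex, λ > 300 nm), degassed cyclohexane (0.01 M), rt
Reagents that add atoms: none
Why: The hydrogen-bonded enol of 10 (C3=O conjugated with C4=C7–OH) absorbs above 300 nm like an enone, its C7 terminus bonds to the internal vinyl carbon C6, the resulting C4/C5 1,4-biradical recombines to the cis-fused acetylcyclobutanol 11, and this strained β-hydroxy ketone opens at once by retro-aldol cleavage of C7–C4 to the C7/C3 1,5-diketone. This is the intramolecular De Mayo reaction of an alkenyl β-diketone, a known reaction class. The cyclohexane ring closes in the 6-exo-trig mode (C7 onto C6 through the four-atom C8–C11 tether) and the transient cyclobutane by radical recombination at C4–C5, only the six-membered ring surviving the fragmentation. The new stereocentre C6 is set in the first bond formation under the control of the resident C10 centre: a chair-like arrangement of the forming ring with the silyloxy group and the vinyl terminus C5 both equatorial leads to the cis compound 12, and because this preference may be incomplete the crude diketone is carried on unseparated with whatever C6 epimer it contains, C6 being placed under thermodynamic control in step 8. The selectivity the step must deliver is the straight regiochemistry (C7–C6/C4–C5) through the enol tautomer whose C=C carries the tether, which is secured because no five-membered closure is possible with this tether, the crossed mode or the other tautomer would need seven- or eight-membered rings, and the gem-dimethyl group at C11 folds the chain toward C7. Pyrex-filtered light, absorbed far more strongly by the enol than by the product ketones, and the photochemical inertness of the silyl ether should leave the rest of the molecule intact.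

Step 7
Reactants: 12 (2S,4S)-4-(tert-butyldimethylsilyloxy)-3,3-dimethyl-2-(3-oxobutyl)cyclohexan-1-one (crude material of step 6); 13 triethyl phosphonoacetate
Product: 15 ethyl (2E)-5-[(3S)-3-(tert-butyldimethylsilyloxy)-2,2-dimethyl-6-oxocyclohexyl]-3-methylpent-2-enoate as the mixture of its C1 epimers, via sodium triethyl phosphonoacetate 14 (not isolated)
Conditions: 13 (1.3 equiv), NaH (1.2 equiv), THF, 0 °C; then 12, 0 → 45 °C; chromatography (removal of the 2Z isomer)
Reagents that add atoms: none
Why: Horner–Wadsworth–Emmons olefination, in which the stabilised phosphonate anion attacks the unhindered methyl ketone (C3) and not the C7 ketone (shielded by the α-branch at C6 and the adjacent quaternary C11), reversible addition favours the E-enoate, and the slight excess of phosphonate over NaH leaves no free base for aldol closure of the 1,5-diketone; the configuration at C6, α to the ring ketone, is not secured at this stage, so the product is carried as the epimer mixture that step 8 converges.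

Step 8
Reactants: 15 ethyl (2E)-5-[(3S)-3-(tert-butyldimethylsilyloxy)-2,2-dimethyl-6-oxocyclohexyl]-3-methylpent-2-enoate (C1-epimer mixture)
Product: 16 ethyl (2E)-5-[(1S,3S)-3-(tert-butyldimethylsilyloxy)-2,2-dimethyl-6-oxocyclohexyl]-3-methylpent-2-enoate (cis)
Conditions: NaOEt (0.2 equiv), EtOH, rt → 40 °C; AcOH quench; chromatography, the recovered trans epimer being resubmitted
Reagents that add atoms: none
Why: Base-mediated epimerisation through the C6=C7 enolate puts C6 under thermodynamic control, under which the cis isomer 16 can hold both the C6 side chain and the C10 silyloxy group equatorial whereas its trans epimer must place one of them axial, so 16 should predominate at equilibrium; the preference may be moderate, hence separation and resubmission of the minor epimer belong to the step, and ethoxide matches the ethyl ester under conditions too mild to deconjugate the enoate.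

Step 9
Reactants: 16 ethyl (2E)-5-[(1S,3S)-3-(tert-butyldimethylsilyloxy)-2,2-dimethyl-6-oxocyclohexyl]-3-methylpent-2-enoate
Product: 17 ethyl (2E)-5-[(1R,3S)-3-(tert-butyldimethylsilyloxy)-2,2-dimethyl-6-methylidenecyclohexyl]-3-methylpent-2-enoate
Conditions: Zn, CH2Br2, TiCl4, THF, −40 → 5 °C (reagent aged); then 16, CH2Cl2, 0 °C → rt
Reagents that add atoms: dibromomethane, BrCBr
Why: Takai–Lombardo methylenation, whose non-basic Zn/Ti methylene reagent converts hindered, enolisable ketones into methylene compounds without epimerising the α-centre and leaves esters and silyl ethers alone, so the C6 configuration set in step 8 is frozen (the descriptor changes from S to R only through the priority rules).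

Step 10
Reactants: 17 ethyl (2E)-5-[(1R,3S)-3-(tert-butyldimethylsilyloxy)-2,2-dimethyl-6-methylidenecyclohexyl]-3-methylpent-2-enoate
Product: 18 (2E)-5-[(1R,3S)-3-(tert-butyldimethylsilyloxy)-2,2-dimethyl-6-methylidenecyclohexyl]-3-methylpent-2-en-1-ol
Conditions: DIBAL-H (2.5 equiv), CH2Cl2, −78 °C; Rochelle salt work-up
Reagents that add atoms: none
Why: 1,2-Reduction of the α,β-unsaturated ester to the allylic alcohol by DIBAL-H, to which the isolated exocyclic olefin and the silyl ether are inert, with retention of the olefin geometry.

Step 11
Reactants: 18 (2E)-5-[(1R,3S)-3-(tert-butyldimethylsilyloxy)-2,2-dimethyl-6-methylidenecyclohexyl]-3-methylpent-2-en-1-ol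
Product: 19 (1S,3R)-3-[(3E)-5-hydroxy-3-methylpent-3-en-1-yl]-2,2-dimethyl-4-methylidenecyclohexan-1-ol
Conditions: TBAF (3 equiv), THF, rt → 45 °C
Reagents that add atoms: none
Why: Fluoride-mediated desilylation of the hindered secondary silyl ether, placed before the coumarin is attached so that the base-sensitive 4-alkoxycoumarin never meets fluoride.

Step 12
Reactants: 19 (1S,3R)-3-[(3E)-5-hydroxy-3-methylpent-3-en-1-yl]-2,2-dimethyl-4-methylidenecyclohexan-1-ol; 20 4-hydroxy-5-methyl-2H-chromen-2-one (4-hydroxy-5-methylcoumarin)
Product: 21 4-{[(2E)-5-[(1R,3S)-3-hydroxy-2,2-dimethyl-6-methylidenecyclohexyl]-3-methylpent-2-en-1-yl]oxy}-5-methyl-2H-chromen-2-one (CNP0172901.1)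
Conditions: 20 (1.05 equiv), PPh3, DIAD, THF, 0 °C → rt
Reagents that add atoms: none
Why: Mitsunobu etherification, in which the acidic 4-hydroxycoumarin is alkylated on O4 by the oxyphosphonium salt of the primary allylic alcohol (SN2, no stereocentre involved), while the secondary hydroxyl flanked by the quaternary C11 is too hindered to be activated, so no protecting group is needed.

**Compound list**

1 | 1-bromo-3-methylbut-2-ene (prenyl bromide) | CC(C)=CCBr | starting material
2 | chloroacetaldehyde (2-chloroethanal, 50 wt% aqueous solution) | ClCC=O | starting material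
3 | prenylzinc bromide, (3-methylbut-2-en-1-yl)zinc bromide | CC(C)=CC[Zn]Br | intermediate (not isolated)
4 | rac-1-chloro-3,3-dimethylpent-4-en-2-ol | C=CC(C)(C)C(O)CCl | intermediate
5 | rac-2-(2-methylbut-3-en-2-yl)oxirane | C=CC(C)(C)C1CO1 | intermediate
6 | (2R)-2-(2-methylbut-3-en-2-yl)oxirane | C=CC(C)(C)[C@@H]1CO1 | intermediate
7 | pentane-2,4-dione (acetylacetone) | CC(=O)CC(C)=O | starting material
8 | acetylacetone dianion (sodium lithium salt) | [Na+].[Li+].[CH2-]C(=O)[CH-]C(C)=O | intermediate (not isolated)
9 | (7S)-7-hydroxy-8,8-dimethyldec-9-ene-2,4-dione | CC(=O)CC(=O)CC[C@H](O)C(C)(C)C=C | intermediate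
10 | (7S)-7-(tert-butyldimethylsilyloxy)-8,8-dimethyldec-9-ene-2,4-dione | CC(=O)CC(=O)CC[C@H](O[Si](C)(C)C(C)(C)C)C(C)(C)C=C | intermediate
11 | 1-[(4S)-4-(tert-butyldimethylsilyloxy)-1-hydroxy-5,5-dimethylbicyclo[4.2.0]octan-8-yl]ethan-1-one (cis-fused photoadduct, diastereomers at C1/C6/C8) | CC(=O)C1CC2C(C)(C)[C@@H](O[Si](C)(C)C(C)(C)C)CCC12O | intermediate (not isolated)
12 | (2S,4S)-4-(tert-butyldimethylsilyloxy)-3,3-dimethyl-2-(3-oxobutyl)cyclohexan-1-one (cis) | O=C1CC[C@H](O[Si](C)(C)C(C)(C)C)C(C)(C)[C@@H]1CCC(C)=O | intermediate
13 | triethyl phosphonoacetate | CCOC(=O)CP(=O)(OCC)OCC | starting material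
14 | sodium triethyl phosphonoacetate (phosphonate carbanion) | CCOC(=O)[CH-]P(=O)(OCC)OCC.[Na+] | intermediate (not isolated)
15 | ethyl (2E)-5-[(3S)-3-(tert-butyldimethylsilyloxy)-2,2-dimethyl-6-oxocyclohexyl]-3-methylpent-2-enoate (mixture of the C1 epimers, cis and trans) | O=C1CC[C@H](O[Si](C)(C)C(C)(C)C)C(C)(C)C1CC/C(C)=C/C(=O)OCC | intermediate
16 | ethyl (2E)-5-[(1S,3S)-3-(tert-butyldimethylsilyloxy)-2,2-dimethyl-6-oxocyclohexyl]-3-methylpent-2-enoate (cis) | O=C1CC[C@H](O[Si](C)(C)C(C)(C)C)C(C)(C)[C@@H]1CC/C(C)=C/C(=O)OCC | intermediate
17 | ethyl (2E)-5-[(1R,3S)-3-(tert-butyldimethylsilyloxy)-2,2-dimethyl-6-methylidenecyclohexyl]-3-methylpent-2-enoate | C=C1CC[C@H](O[Si](C)(C)C(C)(C)C)C(C)(C)[C@@H]1CC/C(C)=C/C(=O)OCC | intermediate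
18 | (2E)-5-[(1R,3S)-3-(tert-butyldimethylsilyloxy)-2,2-dimethyl-6-methylidenecyclohexyl]-3-methylpent-2-en-1-ol | C=C1CC[C@H](O[Si](C)(C)C(C)(C)C)C(C)(C)[C@@H]1CC/C(C)=C/CO | intermediate
19 | (1S,3R)-3-[(3E)-5-hydroxy-3-methylpent-3-en-1-yl]-2,2-dimethyl-4-methylidenecyclohexan-1-ol | C=C1CC[C@H](O)C(C)(C)[C@@H]1CC/C(C)=C/CO | intermediate
20 | 4-hydroxy-5-methyl-2H-chromen-2-one (4-hydroxy-5-methylcoumarin) | Cc1cccc2oc(=O)cc(O)c12 | starting material
21 | 4-{[(2E)-5-[(1R,3S)-3-hydroxy-2,2-dimethyl-6-methylidenecyclohexyl]-3-methylpent-2-en-1-yl]oxy}-5-methyl-2H-chromen-2-one | C=C1CC[C@H](O)C(C)(C)[C@@H]1CC/C(C)=C/COc1cc(=O)oc2cccc(C)c12 | target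

**Step count**

Total: 12 steps. Longest linear sequence: 12 steps (1 → 4 → 5 → 6 → 9 → 10 → 12 → 15 → 16 → 17 → 18 → 19 → 21); acetylacetone, the phosphonate and the coumarin enter as purchased.

**Steps most likely to fail, with fallbacks**

Step 6. The chelated enol may lose its excitation by internal proton transfer faster than it closes the six-membered ring, or the diketone formed may suffer Norrish cleavage before conversion is complete. The fallback sets out from 10 and comes back at 12, and replaces the free enol by a fixed enol ester. Treatment of 10 with NaH and benzyl chloroformate gives benzyl (7S)-7-(tert-butyldimethylsilyloxy)-8,8-dimethyl-2-oxodeca-3,9-dien-4-yl carbonate F1. It is formed together with the regioisomer benzyl (7S)-7-(tert-butyldimethylsilyloxy)-8,8-dimethyl-4-oxodeca-2,9-dien-2-yl carbonate F2, which cannot close a small ring and is returned to 10 by methanolysis (K2CO3, MeOH, 0 °C). Irradiation of F1 (Pyrex) is a β-acyloxy-enone [2+2] cycloaddition and should give benzyl (4S)-8-acetyl-4-(tert-butyldimethylsilyloxy)-5,5-dimethylbicyclo[4.2.0]octan-1-yl carbonate F3, which is stable and can be purified. Hydrogenolysis (H2, Pd/C, EtOAc; no olefin is left in F3) frees the cyclobutanol 11 under neutral conditions, and its retro-aldol opening gives 12, which is carried into step 7 as in the main route.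

Step 8. The equilibrium between the C6 epimers may lie close to unity and the epimers may be hard to separate, so that enrichment by resubmission becomes slow. The fallback sets out from 15 and comes back at 16, and uses kinetic instead of thermodynamic control. Under equilibrating conditions (TMSCl, NaI, Et3N, MeCN) the ketone is converted into the more substituted silyl enol ether, ethyl (2E)-5-[(5S)-5-(tert-butyldimethylsilyloxy)-6,6-dimethyl-2-(trimethylsilyloxy)cyclohex-1-en-1-yl]-3-methylpent-2-enoate F4, in which C6 is trigonal and both epimers have converged. Desilylative protonation at low temperature (TBAF/AcOH, THF, −78 °C) should then deliver the proton axially at C6, anti to the pseudo-axial methyl group of C11 in the half-chair that keeps the C10 silyloxy group equatorial; that is the configuration of 16.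

Step 12. The ambident coumarin may be alkylated on the lactone oxygen (2-alkoxychromone formation), at C3, or with allylic transposition, the peri methyl group at C5 slowing attack through O4. The fallback sets out from 20 and 19 and comes back at 21, with the polarity reversed. POCl3 (Et3N, reflux) converts 20 into 4-chloro-5-methyl-2H-chromen-2-one F5. The sodium alkoxide of the primary hydroxyl of 19 (NaH 1.0 equiv, THF, 0 °C) then displaces the chloride by addition–elimination at C4, which can only give the 4-O ether 21.

**Further compounds**

F1 | step 6 | benzyl (7S)-7-(tert-butyldimethylsilyloxy)-8,8-dimethyl-2-oxodeca-3,9-dien-4-yl carbonate | CC(=O)C=C(OC(=O)OCc1ccccc1)CC[C@H](O[Si](C)(C)C(C)(C)C)C(C)(C)C=C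
F2 | step 6 | benzyl (7S)-7-(tert-butyldimethylsilyloxy)-8,8-dimethyl-4-oxodeca-2,9-dien-2-yl carbonate | CC(OC(=O)OCc1ccccc1)=CC(=O)CC[C@H](O[Si](C)(C)C(C)(C)C)C(C)(C)C=C
F3 | step 6 | benzyl (4S)-8-acetyl-4-(tert-butyldimethylsilyloxy)-5,5-dimethylbicyclo[4.2.0]octan-1-yl carbonate | CC(=O)C1CC2C(C)(C)[C@@H](O[Si](C)(C)C(C)(C)C)CCC12OC(=O)OCc1ccccc1
F4 | step 8 | ethyl (2E)-5-[(5S)-5-(tert-butyldimethylsilyloxy)-6,6-dimethyl-2-(trimethylsilyloxy)cyclohex-1-en-1-yl]-3-methylpent-2-enoate | CCOC(=O)/C=C(\C)CCC1=C(O[Si](C)(C)C)CC[C@H](O[Si](C)(C)C(C)(C)C)C1(C)C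
F5 | step 12 | 4-chloro-5-methyl-2H-chromen-2-one | Cc1cccc2oc(=O)cc(Cl)c12
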